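**Two ratios.** The ratio of intermediate to product stood at 1.31 in the noon run at 20.0 min, and at 0.785 in the midnight run at 5.00 min. So the lead changed hands somewhere between those readings, and I asked what would put a new flask on the wrong side of that change.

common to all: substrate 0.12 M
- noon: partner 1.5 equiv; protic impurity 0.12 M; catalyst 0.5 mol%; run made earlier
- midnight: partner 1.5 equiv; protic impurity 0.12 M; catalyst 2.4 mol%; run made earlier
- gamma: partner 1.50 equiv; protic impurity 0.120 M; catalyst 1.4 mol%; time 30 min
- epsilon: partner 1.50 equiv; protic impurity 0.120 M; catalyst 0.68 mol%; time 30 min
- theta: partner 1.50 equiv; protic impurity 0.120 M; catalyst 2.7 mol%; time 30 min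

| run | time / min | intermediate / % | substrate / % | product / % |
|---|---|---|---|---|
| noon | 2.00 | 40.8 | 54.0 | 2.8 |
| noon | 5.00 | 65.7 | 20.2 | 8.2 |
| noon | 10.0 | 70.0 | 4.8 | 25.1 |
| noon | 15.0 | 63.3 | 2.6 | 34.5 |
| noon | 20.0 | 55.5 | 0.9 | 42.3 |
| midnight | 2.00 | 64.7 | 7.3 | 28.8 |
| midnight | 5.00 | 43.0 | 0.7 | 54.8 |
| midnight | 10.0 | 25.1 | 0.2 | 75.3 |
| midnight | 15.0 | 15.6 | 0 | 83.4 |
| midnight | 20.0 | 12.4 | 1.0 | 84.8 |

(scatter of a reading: 1 percentage point)

- which of these there is most of at the end, counted by the substrate in it, gamma (product / intermediate / substrate)
- which of these there is most of at the end, counted by the substrate in it, epsilon (product / intermediate / substrate)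
- which of these there is most of at the end, counted by the substrate in it, theta (product / intermediate / substrate)
- amount of the one of these that there is most of at the end, in percent of the substrate charged, gamma
- amount of the one of these that there is most of at the end, in percent of the substrate charged, epsilon
- amount of the one of these that there is most of at the end, in percent of the substrate charged, theta

- the analysis behind the earlier runs scatters by 1 percentage point, standard deviation

**Midnight clock.** The recipes differ in their loading of catalyst, so I tested whether loading simply scales time. Over the first 2.00 min, the logarithm of the substrate fraction fell 4.25 times as far at midnight as at noon, against a loading ratio of 4.80. That was close enough for a rough scale. I therefore multiplied each reading time by its loading and divided by the midnight loading. On this clock, the last noon reading fell at 4.17 min. Interpolating the gap between intermediate and product in a straight line put the change of lead at 4.61 min. I called this reading the crossing time: the midnight-clock time at which product overtakes intermediate.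

**Question reversed.** I took the crossing time as a rough mark and not a sharp limit, because the loading ratio had scaled the substrate only approximately: for intermediate to lead at 30 min, I expected a flask's clock to end near that mark or below it. Gamma ended at 17.5 min, epsilon at 8.50 min and theta at 33.8 min. Epsilon came nearest, yet it stood at 1.84 crossing times, and scaling back gave me an estimate of about 16.3 min of real time for its own crossing. So I committed to product leading in gamma, epsilon and theta.

**The forecast.** The forecast gave product at 83% for gamma, product at 63% for epsilon and product at 91% for theta, concluding: “Product dominates in all three.”

**The flasks.** Product led in gamma at 79.9%, in epsilon at 60.7% and in theta at 92.2%.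

    substrate + catalyst → catalyst + intermediate (k = 8.20 L mol⁻¹ s⁻¹)
    partner + catalyst + intermediate → catalyst + product (k = 9.70 L² mol⁻² s⁻¹)
    partner + protic impurity → quenched reagent (k = 0.00680 L mol⁻¹ s⁻¹)

The difference in loading is the main reason theta, at 7.33 crossing times, reached 92.2%, where the same flask gave 60.7% without that difference. Epsilon, at 1.84 crossing times, still held 39.3% as intermediate. Reversing its outcome took an earlier reading: at 12 min, epsilon stood at 0.738 crossing times, below the crossing, and intermediate led with 59.7% against 39.4% of product.

The runs are simulated for substances that don't exist, noise included.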